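## Analysis of the target

1. Target 14 is a diaryl ether of two bromocatechols. Ring A has OH at C1, the ether oxygen at C2, Br at C3, C4 and C5, and H at C6. Ring B has the ether oxygen at C1', H at C2', Br at C3', H at C4', Br at C5' and OH at C6'.
2. There is no stereocentre and no stable axis. The problem is purely constitutional: which oxygen carries which ring, and which carbon carries bromine.
3. The ether oxygen is tri-ortho-substituted (C1–OH and C3–Br on ring A, C6'–OH on ring B) and both rings are electron-poor, so the C–O–C unit is the hardest bond set.
4. Ring B shows the normal ortho/para bromination pattern of its own OH, but ring A does not. C6–H, ortho to C1–OH, is free, while C3 and C5, meta to it, are brominated. This is the pattern of a phenol whose free OH stood at C2, so ring A must be brominated before C2–O is substituted.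
5. The sensitive groups are five C–Br bonds (low-valent metals, organolithium bases, halogen dance) and two acidic phenols.
6. C6'–OH and C3–Br both stand ortho to the ether oxygen. Base, heat or light can therefore close a dibenzo-p-dioxin with loss of HBr, and phenoxides can move an aryl group between catechol oxygens by Smiles rearrangement.
7. The route is built on one feature. The chain O–C1–C2–O–C1'–C6'–O holds all three oxygen atoms and is the hetero ring plus carbonyl oxygen of the 1,4-benzodioxin-2-one 6, with C1' and C6' as its CH2 and C=O carbons. The rest of ring B, C2'(H)–C3'(Br)–C4'(H)–C5'(Br), is atom for atom C6–C5–C4–C3 of 3,5-dibromo-2-pyrone 9.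
8. In ring B the hydroxylated carbon C6' lies beside C–Br and the ether carbon C1' beside C–H, which is the orientation that the polarity of a pyrone cycloaddition delivers.

## Retrosynthetic reasoning

**14 ⇒ 13 ⇒ 12.** Only O–Si bonds are cut. The silyl group on C6'–O is a remnant of the key step, and the one on C1–O is put on in the same flask to keep a free phenol away from the acid-sensitive dienophile. The forward reaction is a mild, non-basic desilylation, so the predioxin motif never meets a hot phenoxide.

**12 ⇒ 11.** The oxygen on C1 of ring A is reconnected to C6', and a hydrogen is placed on C1'. The free phenol of ring A thus becomes the leaving group of an aromatizing elimination. It then needs no protecting group, and all three oxygens can come from one small heterocycle. The forward reaction must expel the aryloxide and not the siloxy group from C6'.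

**11 ⇒ 10 ⇒ 7 + 9 (key disconnection).**
- The bonds C1'–C2' and C5'–C6' of ring B are cut, and the O–C(=O) bridge is restored between C2' and C5'.
- These two bonds separate the oxygenated edge C1'–C6' from the H/Br/H/Br four-carbon unit. Any other pair would split a fragment that can be had whole.
- Ring B then arrives with both bromines, its oxygen and the ether already in place.
- The congested aryl–O–aryl linkage is never made at an aromatic carbon, because the O–C1' bond reduces to an O–C(sp3) bond.
- The forward reaction needs one regiochemistry (CH end of 7 to C6 of 9) and loss of the bridge.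

**7 ⇒ 6.** The O–Si bond is cut. The forward reaction is an enol silylation without strong base, because ring A carries three C–Br bonds and an acidic C–H.

**6 ⇒ 5 ⇒ 4.** The lactone C(=O)–O bond is opened and the C1 oxygen is capped as its methyl ether. The methyl group is what told the two catechol oxygens apart in the earlier steps. The forward reaction cleaves it and closes the six-membered lactone.

**4 ⇒ 2 + 3.** The O–CH2 bond is cut, which later becomes the ether O–C1' bond of 14. A hindered, weakly nucleophilic phenoxide has to attack only a primary, activated carbon of 3.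

**2 ⇒ 1.** Three C–Br bonds are cut. With the C2 oxygen free and the C1 oxygen methylated, the directing effects of 1 write exactly the ring A pattern in one electrophilic bromination.

**9 ⇒ 8.** The C5–Br bond is traced back to the carboxyl group of 8 and the C3–Br bond to a C–H. One operation gives the diene.

## Alternatives that were turned down

**Alternative 1:** the textbook cut of the ether O–C1' bond between two finished arenes.
- Forward step: Ullmann-type O-arylation of 2 (CuI, ligand, Cs2CO3, heat) with 1,5-dibromo-3-iodo-2-methoxybenzene A1. A metal-free variant uses its trivalent-iodine derivative, (3,5-dibromo-2-methoxyphenyl)(mesityl)iodonium triflate A2. Either gives the dimethyl ether A3, and double demethylation follows.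
- Phenol 2 is di-ortho-substituted and weakly nucleophilic, and A1 carries an ortho methoxy group, so a tri-ortho ether must form at a crowded centre.
- Monovalent copper or zerovalent palladium faces one C–I and five C–Br bonds. Phenol 2 is itself an aryl bromide with a phenoxide, which opens oligomerization, halogen scrambling and hydrodebromination.
- Hot carbonate is the very medium for Smiles rearrangement and dioxin closure.
- A1 and A2 cost three to four steps of their own, and two protecting groups must fall at the end.
- Postponing the bromination does not help, because after arylation of C2–O ring A would be brominated at C4 and C6.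

**Alternative 2:** an aryne that takes up C2–O and C3–Br of ring A in one operation.
- Forward step: fluoride treatment of 3,4-dibromo-6-methoxy-2-(trimethylsilyl)phenyl triflate A4 gives the aryne A5. The phenoxide of 3,5-dibromo-2-methoxyphenol A6 adds, and the aryl anion is trapped by a Br+ donor.
- The triple bond C2≡C3 is flanked by C1–OMe and C4–Br. Both are inductive acceptors that send a nucleophile to the far carbon, and the oxygen substituent distorts the aryne more strongly than bromine.
- The phenoxide should therefore bond to C3 and bromine to C2, giving the wrong constitution A7.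
- A4 needs a long sequence on a polybrominated ring, and the aryl anion is easily lost to protonation.

**Alternative 3:** the mirror image of the chosen plan, building ring A instead of ring B.
- Forward step: cycloaddition of 3,4,5-tribromo-2-pyrone A8 with the silyl ketene acetal A9 of 6,8-dibromo-1,4-benzodioxin-2(3H)-one, followed by the same cascade.
- The polarity of the cycloaddition always puts the acetal carbon (later C–OH) beside the C3–Br of the pyrone, and the CH(OAr) carbon beside C6–H.
- Ring A needs the opposite arrangement: ether carbon C2 beside C3–Br, hydroxyl carbon C1 beside C6–H. The matched reaction would give the isomer A10.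
- A8 is not a readily available diene and is more hindered, whereas the ring A pattern costs one bromination of 1.

Key step: step 6

Remark on the chemistry: rotation about both ether C–O bonds is taken as fast, so 14 is treated as achiral. Compounds 10 and 11 are racemic and are drawn as one enantiomer.

## Route

Step 1
Reactants: 1 guaiacol (2-methoxyphenol)
Product: 2 2,3,4-tribromo-6-methoxyphenol (4,5,6-tribromoguaiacol)
Conditions: Br2 (3.1 equiv), AcOH, 15 → 50 °C
Reagents that add atoms: bromine, BrBr
Why: Electrophilic aromatic bromination: the free OH directs bromine to its para and ortho positions and OMe directs the third bromine to its own para position, the site between them. The last C–H (ortho to OMe, meta to OH) is the least activated site of a ring that by then carries three bromines, so the reaction should stop at the tribromide.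

Step 2
Reactants: 2 2,3,4-tribromo-6-methoxyphenol; 3 methyl bromoacetate
Product: 4 methyl 2-(2,3,4-tribromo-6-methoxyphenoxy)acetate
Conditions: K2CO3, DMF, rt → 40 °C
Reagents that add atoms: none
Why: Williamson ether synthesis (SN2): the acidic, hindered phenol is fully deprotonated by K2CO3 and has to attack only a primary α-halo ester carbon. This mild step makes the O–C bond that becomes the diaryl ether bond O–C1' of 14.

Step 3
Reactants: 4 methyl 2-(2,3,4-tribromo-6-methoxyphenoxy)acetate
Product: 6 5,6,7-tribromo-1,4-benzodioxin-2(3H)-one, via hydroxy ester 5 (not isolated)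
Conditions: BBr3 (2.5 equiv), CH2Cl2, −78 → 0 °C; H2O quench, solvent switch; TsOH·H2O (cat.), PhMe, reflux through 4 Å molecular sieves
Reagents that add atoms: none
Why: Lewis acid cleavage of an aryl methyl ether: BBr3 binds the more basic, unhindered OMe oxygen and bromide attacks CH3, while the glycolate oxygen, flanked by Br on an electron-poor ring, is a poor donor. Acid-catalysed 6-exo-trig transesterification then closes the lactone and is driven by removal of MeOH; any ester cleaved to the acid closes to the same lactone.

Step 4
Reactants: 6 5,6,7-tribromo-1,4-benzodioxin-2(3H)-one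
Product: 7 tert-butyl(dimethyl)[(5,6,7-tribromo-1,4-benzodioxin-2-yl)oxy]silane
Conditions: TBSOTf (1.2 equiv), Et3N (1.6 equiv), CH2Cl2, 0 °C → rt; pentane, filtration, used without chromatography
Reagents that add atoms: tert-butyldimethylsilyl trifluoromethanesulfonate, CC(C)(C)[Si](C)(C)OS(=O)(=O)C(F)(F)F
Why: Soft enolization: the carbonyl oxygen is silylated and Et3N removes a proton from the CH2 that is activated by both C=O and O, as in the enol silylation of 1,4-dioxan-2-ones for Ireland–Claisen rearrangements. No free enolate and no strong base occur, so halogen–metal exchange, halogen dance and ketene-forming E1cB opening of the aryl ester are avoided.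

Step 5
Reactants: 8 coumalic acid (2-oxo-2H-pyran-5-carboxylic acid)
Product: 9 3,5-dibromo-2H-pyran-2-one
Conditions: NBS (2.5 equiv), Bu4NBr (cat.), CHCl3, 50 °C
Reagents that add atoms: N-bromosuccinimide, O=C1CCC(=O)N1Br
Why: Hunsdiecker-type bromodecarboxylation replaces the C5 carboxyl group by bromine, and electrophilic bromination takes place at C3, the nucleophilic α-position of the pyrone. Both events occur in one flask.

Step 6
Reactants: 7 tert-butyl(dimethyl)[(5,6,7-tribromo-1,4-benzodioxin-2-yl)oxy]silane; 9 3,5-dibromo-2H-pyran-2-one
Product: 14 3,4,5-tribromo-2-(3,5-dibromo-2-hydroxyphenoxy)phenol (CNP0169944.0), via bridged lactone cycloadduct 10 (not isolated), via cis-dihydrodibenzodioxin 11 (not isolated), via mono-TBS ether 12 (not isolated), via bis-TBS ether 13 (not isolated)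
Conditions: 7 (1.3 equiv), MTBSTFA (1.2 equiv), xylenes, sealed tube, dark, 100 → 135 °C; then Et3N·3HF, THF, rt
Reagents that add atoms: none
Why: Mechanism: the electron-poor diene C3–C6 of 9 and the electron-rich C2=C3 bond of 7 combine in an inverse-electron-demand Diels–Alder reaction to the bridged lactone 10, a retro-[4+2] step expels CO2 to give the cyclohexadiene 11, and β-elimination across C10a–H/C4a–O5 opens the dioxin ring and aromatizes ring B to 12; MTBSTFA (N-tert-butyldimethylsilyl-N-methyltrifluoroacetamide) caps the liberated phenol as 13 so that it cannot protonate unreacted 7, and fluoride then removes both silyl groups. The closest known reaction type is the catechol annulation of 2-pyrones with 1,1,2-trialkoxyethenes (cycloaddition, loss of CO2, loss of an alcohol), together with the known cycloadditions of 9 with vinyl ethers and silyl enol ethers. Ring B is closed by an intermolecular suprafacial [4+2] cycloaddition that forms C1'–C2' and C5'–C6'; the only other ring event is the opening of the six-membered dioxin ring. Regioselectivity: the two oxygen donors on C2 of 7 outweigh the single one on C3, so C3–H is the nucleophilic end and bonds to C6 of 9, the dienoate terminus whose attack places charge on the α-bromo ester unit, and the acetal carbon is left to bond to C3–Br, which puts C6'–O beside C5'–Br and C1'–O beside C2'–H as in 14. The four stereocentres of 10 and the two of 11 are transient, endo and exo adducts converge, and only the cis relation of OTBS and H in 11, fixed by suprafacial addition to the ring alkene, matters. Because of that cis relation C10a–H can stand antiperiplanar only to the C4a–O5 (aryloxy) bond and never to C4a–OSi, and a tribromophenoxide is by far the better leaving group, so ring opening to 12 should win over loss of silanol, which would keep the dioxin ring. No metal and no base are present, so the five C–Br bonds should survive and Smiles rearrangement and dioxin closure should not start.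

## Compound list

1 | guaiacol (2-methoxyphenol) | COc1ccccc1O | starting material
2 | 2,3,4-tribromo-6-methoxyphenol | COc1cc(Br)c(Br)c(Br)c1O | intermediate
3 | methyl bromoacetate | COC(=O)CBr | starting material
4 | methyl 2-(2,3,4-tribromo-6-methoxyphenoxy)acetate | COC(=O)COc1c(OC)cc(Br)c(Br)c1Br | intermediate
5 | methyl 2-(2,3,4-tribromo-6-hydroxyphenoxy)acetate | COC(=O)COc1c(O)cc(Br)c(Br)c1Br | intermediate
6 | 5,6,7-tribromo-1,4-benzodioxin-2(3H)-one | O=C1COc2c(Br)c(Br)c(Br)cc2O1 | intermediate
7 | tert-butyl(dimethyl)[(5,6,7-tribromo-1,4-benzodioxin-2-yl)oxy]silane | CC(C)(C)[Si](C)(C)OC1=COc2c(Br)c(Br)c(Br)cc2O1 | intermediate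
8 | coumalic acid (2-oxo-2H-pyran-5-carboxylic acid) | OC(=O)C1=COC(=O)C=C1 | starting material
9 | 3,5-dibromo-2H-pyran-2-one | O=C1OC=C(Br)C=C1Br | intermediate
10 | racemic cycloadduct: 4,7-dibromo-5-(tert-butyldimethylsilyloxy)-2-oxabicyclo[2.2.2]oct-7-en-3-one, joined at C5 and C6 through two oxygens to the tribromobenzene ring; drawn with these oxygens endo (syn to the C=C bridge) | O=C1O[C@@H]2C(Br)=C[C@@]1(Br)[C@@]3(O[Si](C)(C)C(C)(C)C)Oc4cc(Br)c(Br)c(Br)c4O[C@@H]23 | intermediate
11 | racemic cis-2,4,7,8,9-pentabromo-4a-(tert-butyldimethylsilyloxy)-4a,10a-dihydrodibenzo[b,e][1,4]dioxin | CC(C)(C)[Si](C)(C)O[C@]12Oc3cc(Br)c(Br)c(Br)c3O[C@H]1C=C(Br)C=C2Br | intermediate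
12 | 3,4,5-tribromo-2-[3,5-dibromo-2-(tert-butyldimethylsilyloxy)phenoxy]phenol | CC(C)(C)[Si](C)(C)Oc1c(Br)cc(Br)cc1Oc1c(O)cc(Br)c(Br)c1Br | intermediate
13 | bis(tert-butyldimethylsilyl) ether of 14 | CC(C)(C)[Si](C)(C)Oc1cc(Br)c(Br)c(Br)c1Oc1cc(Br)cc(Br)c1O[Si](C)(C)C(C)(C)C | intermediate
14 | 3,4,5-tribromo-2-(3,5-dibromo-2-hydroxyphenoxy)phenol | Oc1cc(Br)c(Br)c(Br)c1Oc1cc(Br)cc(Br)c1O | target

## Step count and risks

Total step count: 6. Longest linear sequence: 5 (steps 1, 2, 3, 4 and 6). Step 5 is a one-step side branch.

**Key step (step 6).**
- The cycloaddition may be slow. The bond between the acetal carbon of 7 and C3–Br of 9 joins two fully substituted carbons, and the bromoaryloxy groups drain donor strength from the alkene.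
- If the reaction runs stepwise through a zwitterion, silyl transfer to the pyrone-derived carboxylate (a Mukaiyama–Michael-type leak) can compete with ring closure.
- Traces of acid could protonate the siloxy oxygen and steer the elimination towards loss of silanol with retention of the dioxin ring.
- Incomplete capping of the liberated phenol would consume 7 by proton transfer.
- The fallback gives up ring construction and sets out from 2.
  - SNAr on 2-fluorobenzaldehyde (K2CO3, DMAc, 120 °C) gives 2-(2,3,4-tribromo-6-methoxyphenoxy)benzaldehyde F1.
  - Baeyer–Villiger oxidation (mCPBA, CH2Cl2) gives 2-(2,3,4-tribromo-6-methoxyphenoxy)phenyl formate F2.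
  - Cold methanolysis (K2CO3, MeOH, 0 °C) gives 2-(2,3,4-tribromo-6-methoxyphenoxy)phenol F3.
  - Br2 (2 equiv, AcOH) brominates ortho and para to the new OH to give 2,4-dibromo-6-(2,3,4-tribromo-6-methoxyphenoxy)phenol F4.
  - BBr3 in CH2Cl2 cleaves the methyl ether, and the sequence comes back to the route at 14.

**Risk in step 4.**
- The lactone is an activated aryl ester. Ring opening by E1cB to a ketene, C-silylation, and hydrolytic loss of the silyl group during isolation are the likely failures.
- The fallback removes the aryl ester leaving group from the dienophile and sets out from 4.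
  - TBSOTf/Et3N gives the acyclic ketene acetal 1-methoxy-1-(tert-butyldimethylsilyloxy)-2-(2,3,4-tribromo-6-methoxyphenoxy)ethene F5.
  - Heating F5 with 9 runs the same cycloaddition, with loss of CO2 and then of methanol. Mixed methyl silyl ketene acetals usually keep the siloxy group in such aromatizations. The product is tert-butyl[2,4-dibromo-6-(2,3,4-tribromo-6-methoxyphenoxy)phenoxy]dimethylsilane F6.
  - BBr3 cleaves the methyl ether and the sequence comes back to the route at 12, which Et3N·3HF converts into 14.

**Risk in step 3.**
- Ring closure may stay incomplete, because the transesterification equilibrium of an acidic phenol lies towards the open methyl ester.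
- Cleavage of the O–CH2 bond by BBr3 is a lesser danger.
- The fallback replaces the equilibrium by an irreversible acid activation and sets out from 4.
  - LiOH (THF/H2O) gives 2-(2,3,4-tribromo-6-methoxyphenoxy)acetic acid F7.
  - BBr3 gives 2-(2,3,4-tribromo-6-hydroxyphenoxy)acetic acid F8.
  - Cyclodehydration with EDC·HCl in CH2Cl2 comes back to the route at 6.

**Risk in step 1.**
- The third bromination has to enter between two bromines. It may stall, drift to the position ortho to OMe, or run on to the tetrabromide.
- The fallback places the difficult bromine first, under OMe control, and sets out from 1.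
  - Ac2O/pyridine gives 2-methoxyphenyl acetate F9.
  - NBS in MeCN brominates para to OMe to give 5-bromo-2-methoxyphenyl acetate F10.
  - K2CO3/MeOH gives 5-bromo-2-methoxyphenol F11.
  - Br2 (2 equiv, AcOH) then fills the ortho and para positions of the free OH and comes back to the route at 2.

## Further compounds

F1 | step 6 | 2-(2,3,4-tribromo-6-methoxyphenoxy)benzaldehyde | COc1cc(Br)c(Br)c(Br)c1Oc1ccccc1C=O
F2 | step 6 | 2-(2,3,4-tribromo-6-methoxyphenoxy)phenyl formate | COc1cc(Br)c(Br)c(Br)c1Oc1ccccc1OC=O
F3 | step 6 | 2-(2,3,4-tribromo-6-methoxyphenoxy)phenol | COc1cc(Br)c(Br)c(Br)c1Oc1ccccc1O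
F4 | step 6 | 2,4-dibromo-6-(2,3,4-tribromo-6-methoxyphenoxy)phenol | COc1cc(Br)c(Br)c(Br)c1Oc1cc(Br)cc(Br)c1O
F5 | step 4 | 1-methoxy-1-(tert-butyldimethylsilyloxy)-2-(2,3,4-tribromo-6-methoxyphenoxy)ethene (E/Z mixture) | COC(O[Si](C)(C)C(C)(C)C)=COc1c(OC)cc(Br)c(Br)c1Br
F6 | step 4 | tert-butyl[2,4-dibromo-6-(2,3,4-tribromo-6-methoxyphenoxy)phenoxy]dimethylsilane | COc1cc(Br)c(Br)c(Br)c1Oc1cc(Br)cc(Br)c1O[Si](C)(C)C(C)(C)C
F7 | step 3 | 2-(2,3,4-tribromo-6-methoxyphenoxy)acetic acid | COc1cc(Br)c(Br)c(Br)c1OCC(=O)O
F8 | step 3 | 2-(2,3,4-tribromo-6-hydroxyphenoxy)acetic acid | OC(=O)COc1c(O)cc(Br)c(Br)c1Br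
F9 | step 1 | 2-methoxyphenyl acetate | COc1ccccc1OC(C)=O
F10 | step 1 | 5-bromo-2-methoxyphenyl acetate | COc1ccc(Br)cc1OC(C)=O
F11 | step 1 | 5-bromo-2-methoxyphenol | COc1ccc(Br)cc1O
A1 | alternative 1 | 1,5-dibromo-3-iodo-2-methoxybenzene | COc1c(Br)cc(Br)cc1I
A2 | alternative 1 | (3,5-dibromo-2-methoxyphenyl)(mesityl)iodonium trifluoromethanesulfonate | COc1c(Br)cc(Br)cc1[I+]c1c(C)cc(C)cc1C.[O-]S(=O)(=O)C(F)(F)F
A3 | alternative 1 | 1,2,3-tribromo-4-(3,5-dibromo-2-methoxyphenoxy)-5-methoxybenzene | COc1cc(Br)c(Br)c(Br)c1Oc1cc(Br)cc(Br)c1OC
A4 | alternative 2 | 3,4-dibromo-6-methoxy-2-(trimethylsilyl)phenyl trifluoromethanesulfonate | COc1cc(Br)c(Br)c([Si](C)(C)C)c1OS(=O)(=O)C(F)(F)F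
A5 | alternative 2 | 3,4-dibromo-6-methoxy-1,2-didehydrobenzene (aryne) | COC1=CC(Br)=C(Br)C#C1
A6 | alternative 2 | 3,5-dibromo-2-methoxyphenol | COc1c(O)cc(Br)cc1Br
A7 | alternative 2 | 1,2,4-tribromo-3-(3,5-dibromo-2-methoxyphenoxy)-5-methoxybenzene | COc1cc(Br)c(Br)c(Oc2cc(Br)cc(Br)c2OC)c1Br
A8 | alternative 3 | 3,4,5-tribromo-2H-pyran-2-one | O=C1OC=C(Br)C(Br)=C1Br
A9 | alternative 3 | tert-butyl[(6,8-dibromo-1,4-benzodioxin-2-yl)oxy]dimethylsilane | CC(C)(C)[Si](C)(C)OC1=COc2cc(Br)cc(Br)c2O1
A10 | alternative 3 | 2,3,4-tribromo-6-(3,5-dibromo-2-hydroxyphenoxy)phenol | Oc1c(Br)c(Br)c(Br)cc1Oc1cc(Br)cc(Br)c1O
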